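**Retrosynthetic overview**

1. The last C–C bond is C12–C13, made by sp3–sp2 Negishi coupling of a decalin alkylzinc with a butenolide enol triflate; the triflate comes from dimethyl L-tartrate acetonide (C14 and C15 bought, C16 by CBS reduction, butenolide ring by ring-closing metathesis).
2. On the decalin, the C9 chain, C8 (Me/OH) and C6–OH are grown on a 6,8-dioxygenated ring B: Stork–Danheiser alkylation and methyl addition, enone epoxidation/SmI2, then Li/NH3.
3. Ring A (C1–C2–C3–C4–C5–C10) is closed last by the C4–C5 bond: Lewis-acid opening of an (R)-2,2-disubstituted epoxide by one enol ether of a mirror-symmetric Birch bis-enol ether. The single bought centre (C4, from (S)-2-methylglycidol) is meant to set C4, C5 and C10 in this one event.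
4. Enabling feature: ring B carries oxygen on C6 and C8 (1,3 across C7), so C5 and C9 are equivalent α-carbons flanking C10 and ring B maps onto 3,5-dimethoxybenzoic acid (Birch reduction–methylation, C10 prochiral); the C18 hydroxyl sits 1,4 to O6 (O18–C18–C4–C5–C6), the retron of an epoxide plus an enol ether.
5. Ring order: butenolide (step 7); ring B is never closed (bought arene, dearomatised in step 9); ring A (step 17).

Key step: step 17

Remark on numbering: labdane-type locants are used for the decalin (ring A = C1–C5, C10; ring B = C5–C10; C18 = CH2OH on C4, C19 = 4-methyl, C20 = 10-methyl, C17 = 8-methyl; side chain C11–C16); β is the face of the 10-methyl group.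

**Route**

Step 1
Reactants: 1 dimethyl (4R,5R)-2,2-dimethyl-1,3-dioxolane-4,5-dicarboxylate (dimethyl L-tartrate acetonide)
Product: 2 (4R,5R)-N4,N5-dimethoxy-N4,N5,2,2-tetramethyl-1,3-dioxolane-4,5-dicarboxamide
Conditions: MeNHOMe·HCl, i-PrMgCl, THF, −20 °C
Reagents that add atoms: N,O-dimethylhydroxylamine hydrochloride, CNOC.Cl
Why: Magnesium-amide aminolysis of esters (Weinreb amide formation) should convert both esters and leave the two stereocentres of the trans-dioxolane untouched.

Step 2
Reactants: 2 bis-Weinreb amide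
Product: 3 (4R,5R)-5-acetyl-N-methoxy-N,2,2-trimethyl-1,3-dioxolane-4-carboxamide
Conditions: MeMgBr (1 equiv), THF, −78 to 0 °C; aq. NH4Cl
Reagents that add atoms: methylmagnesium bromide, C[Mg]Br
Why: Weinreb ketone synthesis: the chelated tetrahedral adduct prevents over-addition and, with one equivalent of Grignard reagent, the C2-symmetric bis-amide should react once to give the methyl ketone that becomes C13 and its =CH2.

Step 3
Reactants: 3 keto amide
Product: 4 1-[(4R,5R)-5-[methoxy(methyl)carbamoyl]-2,2-dimethyl-1,3-dioxolan-4-yl]ethenyl trifluoromethanesulfonate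
Conditions: KHMDS, PhNTf2, THF, −78 °C
Reagents that add atoms: N-phenylbis(trifluoromethanesulfonimide), O=S(=O)(N(c1ccccc1)S(=O)(=O)C(F)(F)F)C(F)(F)F
Why: Kinetic deprotonation of the methyl ketone at CH3 (the alkoxy-bearing methine is hindered and poorly aligned in the dioxolane) and O-sulfonylation should give the 2-triflyloxy-1-alkene, the future C13(=CH2) coupling site.

Step 4
Reactants: 4 enol triflate amide
Product: 5 1-[(4R,5R)-2,2-dimethyl-5-(2-methylprop-2-enoyl)-1,3-dioxolan-4-yl]ethenyl trifluoromethanesulfonate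
Conditions: isopropenylmagnesium bromide, THF, −78 to 0 °C; aq. NH4Cl
Reagents that add atoms: isopropenylmagnesium bromide, CC(=C)[Mg]Br
Why: Second Weinreb ketone synthesis; the enol triflate should be inert to the Grignard reagent at low temperature and the α-alkoxy centre stays in the favoured trans-dioxolane.

Step 5
Reactants: 5 isopropenyl ketone
Product: 6 1-[(4R,5S)-5-[(1R)-1-hydroxy-2-methylprop-2-en-1-yl]-2,2-dimethyl-1,3-dioxolan-4-yl]ethenyl trifluoromethanesulfonate
Conditions: (R)-2-methyl-CBS-oxazaborolidine (cat.), catecholborane, toluene, −78 °C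
Reagents that add atoms: none
Why: Corey–Bakshi–Shibata reduction with the isopropenyl group as the large substituent should give the (R)-carbinol C16 (15,16-syn), which is also the Felkin–Anh product of 1,2-reduction next to the dioxolane oxygen, so reagent and substrate control should be matched.

Step 6
Reactants: 6 allylic alcohol
Product: 7 (1R)-1-[(4S,5R)-2,2-dimethyl-5-[1-(trifluoromethylsulfonyloxy)ethenyl]-1,3-dioxolan-4-yl]-2-methylprop-2-en-1-yl prop-2-enoate
Conditions: acryloyl chloride, i-Pr2NEt, DMAP (cat.), CH2Cl2, −78 to 0 °C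
Reagents that add atoms: acryloyl chloride, C=CC(=O)Cl
Why: Standard O-acylation of the allylic alcohol installs C28–C30 of the butenolide without touching C16.

Step 7
Reactants: 7 acrylate
Product: 8 1-[(4R,5S)-2,2-dimethyl-5-[(2R)-3-methyl-5-oxo-2,5-dihydrofuran-2-yl]-1,3-dioxolan-4-yl]ethenyl trifluoromethanesulfonate
Conditions: Grubbs second-generation catalyst (cat.), toluene, 80 °C
Reagents that add atoms: none
Why: Ring-closing metathesis between the acrylate and the 1,1-disubstituted alkene closes the 4-methylbutenolide (trisubstituted alkene, hence a second-generation Ru catalyst and heat), while the electron-poor enol triflate alkene should not take part.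

Step 8
Reactants: 9 (S)-2-methylglycidol [(2S)-2-methyloxiran-2-yl]methanol
Product: 10 tert-butyldimethyl{[(2R)-2-methyloxiran-2-yl]methoxy}silane
Conditions: TBSCl, imidazole, CH2Cl2, 0 °C
Reagents that add atoms: tert-butyldimethylsilyl chloride, CC(C)(C)[Si](C)(C)Cl
Why: Silylation of the primary alcohol; the quaternary epoxide carbon is not involved, so the bought stereocentre is carried unchanged (the descriptor becomes R only by priority).

Step 9
Reactants: 11 3,5-dimethoxybenzoic acid
Product: 13 3,5-dimethoxy-1-methylcyclohexa-2,5-diene-1-carboxylic acid, via dilithium dienolate 12 (not isolated)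
Conditions: Li, NH3(l), THF, −78 °C; then MeI; aq. NH4Cl, careful acidification
Reagents that add atoms: iodomethane, CI
Why: Birch reduction of the benzoate gives the cross-conjugated dienolate (carbanion at the carboxyl-bearing carbon), and C-methylation creates the quaternary C10 while both methyl enol ethers remain; the product is achiral (mirror plane through C10 and C7).

Step 10
Reactants: 13 Birch acid
Product: 14 (3,5-dimethoxy-1-methylcyclohexa-2,5-dien-1-yl)methanol
Conditions: LiAlH4, THF, 0 °C to rt; basic work-up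
Reagents that add atoms: none
Why: Hydride reduction of the carboxylic acid to the primary alcohol; enol ethers are inert to LiAlH4.

Step 11
Reactants: 14 dienyl carbinol
Product: 15 3,5-dimethoxy-1-methylcyclohexa-2,5-diene-1-carbaldehyde
Conditions: TPAP (cat.), NMO, 4 Å MS, CH2Cl2, rt
Reagents that add atoms: none
Why: Ley–Griffith oxidation under neutral conditions should give the non-enolisable aldehyde without hydrolysing the acid-labile enol ethers.

Step 12
Reactants: 15 aldehyde
Product: 16 3-ethynyl-1,5-dimethoxy-3-methylcyclohexa-1,4-diene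
Conditions: dimethyl (1-diazo-2-oxopropyl)phosphonate, K2CO3, MeOH, 0 °C to rt
Reagents that add atoms: dimethyl (1-diazo-2-oxopropyl)phosphonate, CC(=O)C(=[N+]=[N-])P(=O)(OC)OC
Why: Seyferth–Gilbert homologation (Ohira–Bestmann reagent) turns the aldehyde into the terminal alkyne (C1 and C2 of ring A) under basic conditions that the enol ethers tolerate.

Step 13
Reactants: 16 alkyne; 10 silyl glycidyl ether
Product: 17 (2R)-1-(tert-butyldimethylsilyloxy)-5-(3,5-dimethoxy-1-methylcyclohexa-2,5-dien-1-yl)-2-methylpent-4-yn-2-ol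
Conditions: n-BuLi, BF3·OEt2, THF, −78 °C; Et3N quench
Reagents that add atoms: none
Why: Yamaguchi-type opening of the 2,2-disubstituted epoxide by the lithium alkynyltrifluoroborate at its CH2 carbon (C3) joins the chain and leaves the tertiary carbinol C4 configured as bought.

Step 14
Reactants: 17 alkynyl carbinol
Product: 18 (2R)-1-(tert-butyldimethylsilyloxy)-5-(3,5-dimethoxy-1-methylcyclohexa-2,5-dien-1-yl)-2-methylpentan-2-ol
Conditions: 2-nitrobenzenesulfonylhydrazide, Et3N, CH2Cl2, rt (repeated charges)
Reagents that add atoms: none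
Why: Diimide saturates the alkyne to the C1–C2 ethylene unit but should not reduce the electron-rich trisubstituted enol ethers; no stereocentre is involved.

Step 15
Reactants: 18 silyl ether
Product: 19 (2R)-5-(3,5-dimethoxy-1-methylcyclohexa-2,5-dien-1-yl)-2-methylpentane-1,2-diol
Conditions: TBAF, THF, 0 °C
Reagents that add atoms: none
Why: Fluoride cleavage of the primary TBS ether frees the 1,2-diol under non-acidic conditions.

Step 16
Reactants: 19 diol
Product: 21 (2R)-2-[3-(3,5-dimethoxy-1-methylcyclohexa-2,5-dien-1-yl)propyl]-2-methyloxirane, via monotosylate 20 (not isolated)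
Conditions: TsCl, Et3N, DMAP (cat.), CH2Cl2, 0 °C; then K2CO3, MeOH, rt
Reagents that add atoms: none
Why: Selective tosylation of the primary hydroxyl and 3-exo-tet displacement by the tertiary alkoxide give the (R)-epoxide with C4 unchanged, all under basic conditions compatible with the enol ethers.

Step 17
Reactants: 21 epoxy bis-enol ether
Product: 22 6α,18-epoxy-6β,8-dimethoxy-4β,10β-dimethyl-5β-H-decal-8(9)-ene (tricyclic mixed ketal; A/B cis)
Conditions: Me2AlCl (2 equiv), 2,6-di-tert-butyl-4-methylpyridine (cat.), CH2Cl2, −78 °C; Et3N, then aq. Rochelle salt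
Reagents that add atoms: none
Why: Proposed new method: Me2AlCl activates the epoxide, one of the two diastereotopic enol ether carbons (C5) opens it at the tertiary carbon C4 with inversion (6-exo with respect to the epoxide, closing ring A), and the aluminium alkoxide on C18 then collapses onto the C6 oxocarbenium ion (5-exo, temporary oxolane), so the event is a formal (3+2) addition of the C4–O unit across C5=C6; the closest known reaction types are epoxide-initiated cation–olefin cyclisations with enol ether π-nucleophiles and group-selective Prins cyclisations of Birch-derived cyclohexa-1,4-dienes. C4 is set by inversion of the purchased epoxide centre. C5 is set by delivery of C4 to the ring-B face that carries the tether, which gives the cis ring fusion (corrected in step 20 by epimerisation next to the C6 carbonyl). C10 is set by the choice between the two enol ethers: in the chair-like transition state the epoxide CH2, tied back toward the departing oxygen, should take the position over ring B from which its oxygen reaches C6, while the freely rotating methyl points outward, which places the 4-methyl cis to the 10-methyl. The step needs this group selectivity and C-alkylation at the tertiary carbon rather than 1,2-hydride shift of the epoxide; the high nucleophilicity of the enol ether, the six-membered closure and the low temperature are relied on for that.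

Step 18
Reactants: 22 mixed ketal
Product: 23 6,18-epoxy-4β,10β-dimethyl-5β-H-decal-6-en-8-one (cyclic vinylogous ester; A/B cis)
Conditions: PPTS (cat.), acetone/H2O, rt; azeotrope with toluene
Reagents that add atoms: water, O
Why: Acid hydrolysis of the enol ether frees the C8 ketone, and loss of methanol from the cyclic ketal with deprotonation at C7 gives the vinylogous ester; because O18 can only reach C6, the two ring-B carbonyl groups are differentiated, and C5 is not touched.

Step 19
Reactants: 23 vinylogous ester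
Product: 24 9β-allyl-6,18-epoxy-4β,10β-dimethyl-5β-H-decal-6-en-8-one
Conditions: LDA, allyl bromide, DMPU, THF, −78 to −20 °C
Reagents that add atoms: allyl bromide, C=CCBr
Why: Stork–Danheiser alkylation: LDA removes an α'-hydrogen (C9 is the only α'-CH2) and allyl bromide should attack the cross-conjugated enolate on the convex β face of the cis-fused tricycle, anti to the pseudoaxial C1–C10 bond, placing the allyl group cis to the 10-methyl.

Step 20
Reactants: 24 allylated vinylogous ester
Product: 26 9β-allyl-18-hydroxy-4β,8,10β-trimethyl-5α-H-decal-7-en-6-one (A/B trans), via tertiary carbinol 25 (not isolated)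
Conditions: MeLi, CeCl3, THF, −78 °C; then 2 M HCl, THF, 45 °C
Reagents that add atoms: methyllithium, C[Li]; water, O
Why: Stork–Danheiser carbonyl transposition: the organocerium reagent adds 1,2 to the C8 carbonyl, acid converts the tertiary allylic alcohol/enol ether into the 8-methyl-7-en-6-one and releases C18–OH, and acid-catalysed enolisation of the freed C6 ketone should equilibrate C5 to the more stable trans ring fusion.

Step 21
Reactants: 26 enone
Product: 27 9β-allyl-7α,8α-epoxy-18-hydroxy-4β,8β,10β-trimethyl-5α-H-decalin-6-one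
Conditions: 30% H2O2, NaOH, MeOH, 0 °C to rt
Reagents that add atoms: hydrogen peroxide, OO
Why: Weitz–Scheffer nucleophilic epoxidation: hydroperoxide should add to C8 from the α face, away from the axial 10-methyl and the 9β-allyl group, which sets the C8–O bond α.

Step 22
Reactants: 27 epoxy ketone
Product: 28 9β-allyl-8α,18-dihydroxy-4β,8β,10β-trimethyl-5α-H-decalin-6-one
Conditions: SmI2, THF/MeOH, −90 °C
Reagents that add atoms: none
Why: SmI2 reduction of the α,β-epoxy ketone cleaves only the C7–O bond and gives the β-hydroxy ketone with the C8 oxygen and its configuration retained.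

Step 23
Reactants: 28 hydroxy ketone
Product: 29 9β-allyl-4β,8β,10β-trimethyl-5α-H-decalin-6α,8α,18-triol
Conditions: Li, NH3(l), THF, MeOH, −78 °C; solid NH4Cl
Reagents that add atoms: none
Why: Dissolving-metal reduction of the hindered C6 ketone should give the thermodynamically favoured equatorial 6α-alcohol (the 6β epimer would be 1,3-diaxial to the 4β- and 10β-methyl groups) and leaves the isolated terminal alkene.

Step 24
Reactants: 29 triol
Product: 30 9β-allyl-4β,8β,10β-trimethyl-6α,8α,18-tris(triethylsilyloxy)-5α-H-decalin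
Conditions: TESOTf (excess), 2,6-lutidine, CH2Cl2, −78 to 0 °C
Reagents that add atoms: triethylsilyl trifluoromethanesulfonate, CC[Si](CC)(CC)OS(=O)(=O)C(F)(F)F
Why: A silyl triflate with a hindered base silylates the primary, secondary and tertiary hydroxyls so that no acidic hydrogen remains for the organozinc step.

Step 25
Reactants: 30 tris-silyl ether
Product: 33 9β-(2-hydroxyethyl)-4β,8β,10β-trimethyl-6α,8α,18-tris(triethylsilyloxy)-5α-H-decalin, via ozonide 31 (not isolated), via aldehyde 32 (not isolated)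
Conditions: O3, CH2Cl2, −78 °C; then NaBH4, MeOH, −78 to 0 °C
Reagents that add atoms: ozone, [O-][O+]=O
Why: Ozonolysis of the only alkene and in-situ borohydride reduction shorten the allyl group to the C11–C12 hydroxyethyl chain.

Step 26
Reactants: 33 primary alcohol
Product: 34 9β-(2-iodoethyl)-4β,8β,10β-trimethyl-6α,8α,18-tris(triethylsilyloxy)-5α-H-decalin
Conditions: I2, PPh3, imidazole, CH2Cl2, 0 °C
Reagents that add atoms: iodine, II
Why: Appel-type iodination (Garegg–Samuelsson conditions) converts the unhindered primary alcohol into the iodide; imidazole buffers the medium for the silyl ethers.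

Step 27
Reactants: 34 iodide; 8 butenolide enol triflate
Product: 36 6,8,18-tris(triethylsilyl) ether 14,15-acetonide of the target, via alkylzinc iodide 35 (not isolated)
Conditions: Zn dust (activated), DMA, 40 °C; then 8, PdCl2(dppf) (cat.), LiCl, THF/DMA, 40 °C
Reagents that add atoms: none
Why: Zinc insertion into the primary iodide and Pd-catalysed Negishi sp3–sp2 coupling with the enol triflate form the C12–C13 bond under neutral conditions that should spare the base-sensitive butenolide and touch no stereocentre.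

Step 28
Reactants: 36 protected target
Product: 37 CNP0301623.1 (target)
Conditions: 1 M HCl, THF/MeOH, rt
Reagents that add atoms: none
Why: Mild aqueous acid should remove the three triethylsilyl ethers and the acetonide in one operation without dehydrating the tertiary or allylic alcohols.

**Compound list**

1 | dimethyl (4R,5R)-2,2-dimethyl-1,3-dioxolane-4,5-dicarboxylate | COC(=O)[C@@H]1OC(C)(C)O[C@H]1C(=O)OC | starting material
2 | (4R,5R)-N4,N5-dimethoxy-N4,N5,2,2-tetramethyl-1,3-dioxolane-4,5-dicarboxamide | CON(C)C(=O)[C@@H]1OC(C)(C)O[C@H]1C(=O)N(C)OC | intermediate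
3 | (4R,5R)-5-acetyl-N-methoxy-N,2,2-trimethyl-1,3-dioxolane-4-carboxamide | CC(=O)[C@@H]1OC(C)(C)O[C@H]1C(=O)N(C)OC | intermediate
4 | 1-[(4R,5R)-5-[methoxy(methyl)carbamoyl]-2,2-dimethyl-1,3-dioxolan-4-yl]ethenyl trifluoromethanesulfonate | C=C(OS(=O)(=O)C(F)(F)F)[C@@H]1OC(C)(C)O[C@H]1C(=O)N(C)OC | intermediate
5 | 1-[(4R,5R)-2,2-dimethyl-5-(2-methylprop-2-enoyl)-1,3-dioxolan-4-yl]ethenyl trifluoromethanesulfonate | C=C(OS(=O)(=O)C(F)(F)F)[C@@H]1OC(C)(C)O[C@H]1C(=O)C(C)=C | intermediate
6 | 1-[(4R,5S)-5-[(1R)-1-hydroxy-2-methylprop-2-en-1-yl]-2,2-dimethyl-1,3-dioxolan-4-yl]ethenyl trifluoromethanesulfonate | C=C(OS(=O)(=O)C(F)(F)F)[C@@H]1OC(C)(C)O[C@H]1[C@H](O)C(C)=C | intermediate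
7 | (1R)-1-[(4S,5R)-2,2-dimethyl-5-[1-(trifluoromethylsulfonyloxy)ethenyl]-1,3-dioxolan-4-yl]-2-methylprop-2-en-1-yl prop-2-enoate | C=C(OS(=O)(=O)C(F)(F)F)[C@@H]1OC(C)(C)O[C@H]1[C@H](OC(=O)C=C)C(C)=C | intermediate
8 | 1-[(4R,5S)-2,2-dimethyl-5-[(2R)-3-methyl-5-oxo-2,5-dihydrofuran-2-yl]-1,3-dioxolan-4-yl]ethenyl trifluoromethanesulfonate | C=C(OS(=O)(=O)C(F)(F)F)[C@@H]1OC(C)(C)O[C@H]1[C@@H]2OC(=O)C=C2C | intermediate
9 | (S)-2-methylglycidol | C[C@]1(CO)CO1 | starting material
10 | tert-butyldimethyl{[(2R)-2-methyloxiran-2-yl]methoxy}silane | C[C@]1(CO[Si](C)(C)C(C)(C)C)CO1 | intermediate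
11 | 3,5-dimethoxybenzoic acid | COc1cc(cc(OC)c1)C(=O)O | starting material
12 | dilithium 3,5-dimethoxycyclohexa-2,5-dien-1-ide-1-carboxylate | [Li+].[Li+].COC1=C[C-](C(=O)[O-])C=C(OC)C1 | intermediate
13 | 3,5-dimethoxy-1-methylcyclohexa-2,5-diene-1-carboxylic acid | COC1=CC(C)(C(=O)O)C=C(OC)C1 | intermediate
14 | (3,5-dimethoxy-1-methylcyclohexa-2,5-dien-1-yl)methanol | COC1=CC(C)(CO)C=C(OC)C1 | intermediate
15 | 3,5-dimethoxy-1-methylcyclohexa-2,5-diene-1-carbaldehyde | COC1=CC(C)(C=O)C=C(OC)C1 | intermediate
16 | 3-ethynyl-1,5-dimethoxy-3-methylcyclohexa-1,4-diene | COC1=CC(C)(C#C)C=C(OC)C1 | intermediate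
17 | (2R)-1-(tert-butyldimethylsilyloxy)-5-(3,5-dimethoxy-1-methylcyclohexa-2,5-dien-1-yl)-2-methylpent-4-yn-2-ol | COC1=CC(C)(C#CC[C@@](C)(O)CO[Si](C)(C)C(C)(C)C)C=C(OC)C1 | intermediate
18 | (2R)-1-(tert-butyldimethylsilyloxy)-5-(3,5-dimethoxy-1-methylcyclohexa-2,5-dien-1-yl)-2-methylpentan-2-ol | COC1=CC(C)(CCC[C@@](C)(O)CO[Si](C)(C)C(C)(C)C)C=C(OC)C1 | intermediate
19 | (2R)-5-(3,5-dimethoxy-1-methylcyclohexa-2,5-dien-1-yl)-2-methylpentane-1,2-diol | COC1=CC(C)(CCC[C@@](C)(O)CO)C=C(OC)C1 | intermediate
20 | (2R)-5-(3,5-dimethoxy-1-methylcyclohexa-2,5-dien-1-yl)-2-hydroxy-2-methylpentyl 4-methylbenzenesulfonate | COC1=CC(C)(CCC[C@@](C)(O)COS(=O)(=O)c2ccc(C)cc2)C=C(OC)C1 | intermediate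
21 | (2R)-2-[3-(3,5-dimethoxy-1-methylcyclohexa-2,5-dien-1-yl)propyl]-2-methyloxirane | COC1=CC(C)(CCC[C@]2(C)CO2)C=C(OC)C1 | intermediate
22 | 6α,18-epoxy-6β,8-dimethoxy-4β,10β-dimethyl-5β-H-decal-8(9)-ene (tricyclic mixed ketal; A/B cis) | COC1=C[C@@]2(C)CCC[C@@]3(C)CO[C@@](OC)(C1)[C@@H]23 | intermediate
23 | 6,18-epoxy-4β,10β-dimethyl-5β-H-decal-6-en-8-one (cyclic vinylogous ester; A/B cis) | O=C1C[C@@]2(C)CCC[C@@]3(C)COC(=C1)[C@@H]23 | intermediate
24 | 9β-allyl-6,18-epoxy-4β,10β-dimethyl-5β-H-decal-6-en-8-one | O=C1[C@H](CC=C)[C@@]2(C)CCC[C@@]3(C)COC(=C1)[C@@H]23 | intermediate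
25 | 9β-allyl-6,18-epoxy-4β,8,10β-trimethyl-5β-H-decal-6-en-8-ol (C8 configuration not defined) | CC1(O)[C@H](CC=C)[C@@]2(C)CCC[C@@]3(C)COC(=C1)[C@@H]23 | intermediate
26 | 9β-allyl-18-hydroxy-4β,8,10β-trimethyl-5α-H-decal-7-en-6-one (A/B trans) | C=CC[C@@H]1[C@@]2(C)CCC[C@@](C)(CO)[C@@H]2C(=O)C=C1C | intermediate
27 | 9β-allyl-7α,8α-epoxy-18-hydroxy-4β,8β,10β-trimethyl-5α-H-decalin-6-one | C=CC[C@@H]1[C@@]2(C)CCC[C@@](C)(CO)[C@@H]2C(=O)[C@H]3O[C@@]13C | intermediate
28 | 9β-allyl-8α,18-dihydroxy-4β,8β,10β-trimethyl-5α-H-decalin-6-one | C=CC[C@@H]1[C@@]2(C)CCC[C@@](C)(CO)[C@@H]2C(=O)C[C@@]1(C)O | intermediate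
29 | 9β-allyl-4β,8β,10β-trimethyl-5α-H-decalin-6α,8α,18-triol | C=CC[C@@H]1[C@@]2(C)CCC[C@@](C)(CO)[C@@H]2[C@@H](O)C[C@@]1(C)O | intermediate
30 | 9β-allyl-4β,8β,10β-trimethyl-6α,8α,18-tris(triethylsilyloxy)-5α-H-decalin | C=CC[C@@H]1[C@@]2(C)CCC[C@@](C)(CO[Si](CC)(CC)CC)[C@@H]2[C@@H](O[Si](CC)(CC)CC)C[C@@]1(C)O[Si](CC)(CC)CC | intermediate
31 | 1,2,4-trioxolane (ozonide) of 30 (configuration of the trioxolane carbon not defined) | C1OC(OO1)C[C@@H]2[C@@]3(C)CCC[C@@](C)(CO[Si](CC)(CC)CC)[C@@H]3[C@@H](O[Si](CC)(CC)CC)C[C@@]2(C)O[Si](CC)(CC)CC | intermediate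
32 | 9β-(2-oxoethyl)-4β,8β,10β-trimethyl-6α,8α,18-tris(triethylsilyloxy)-5α-H-decalin | O=CC[C@@H]1[C@@]2(C)CCC[C@@](C)(CO[Si](CC)(CC)CC)[C@@H]2[C@@H](O[Si](CC)(CC)CC)C[C@@]1(C)O[Si](CC)(CC)CC | intermediate
33 | 9β-(2-hydroxyethyl)-4β,8β,10β-trimethyl-6α,8α,18-tris(triethylsilyloxy)-5α-H-decalin | OCC[C@@H]1[C@@]2(C)CCC[C@@](C)(CO[Si](CC)(CC)CC)[C@@H]2[C@@H](O[Si](CC)(CC)CC)C[C@@]1(C)O[Si](CC)(CC)CC | intermediate
34 | 9β-(2-iodoethyl)-4β,8β,10β-trimethyl-6α,8α,18-tris(triethylsilyloxy)-5α-H-decalin | ICC[C@@H]1[C@@]2(C)CCC[C@@](C)(CO[Si](CC)(CC)CC)[C@@H]2[C@@H](O[Si](CC)(CC)CC)C[C@@]1(C)O[Si](CC)(CC)CC | intermediate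
35 | alkylzinc iodide derived from 34 | I[Zn]CC[C@@H]1[C@@]2(C)CCC[C@@](C)(CO[Si](CC)(CC)CC)[C@@H]2[C@@H](O[Si](CC)(CC)CC)C[C@@]1(C)O[Si](CC)(CC)CC | intermediate
36 | 6,8,18-tris(triethylsilyl) ether 14,15-acetonide of the target | C=C(CC[C@@H]1[C@@]2(C)CCC[C@@](C)(CO[Si](CC)(CC)CC)[C@@H]2[C@@H](O[Si](CC)(CC)CC)C[C@@]1(C)O[Si](CC)(CC)CC)[C@@H]3OC(C)(C)O[C@H]3[C@@H]4OC(=O)C=C4C | intermediate
37 | CNP0301623.1 | C=C(CC[C@@H]1[C@@]2(C)CCC[C@@](C)(CO)[C@@H]2[C@@H](O)C[C@@]1(C)O)[C@H](O)[C@@H](O)[C@@H]1OC(=O)C=C1C | target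

**Step count and risks**

Total step count: 28. Longest linear sequence: 20 steps (steps 9–28, from 11).

Steps most likely to fail:

Step 17 (the step that carries the new-method label). The two diastereotopic enol ethers may not be discriminated well enough, so that the relay from C4 to C10 gives both C10 series. The epoxide may also isomerise by hydride shift before the C–C bond forms. Fallback with known chemistry, from aldehyde 15 back to 23: the C4–C5 bond is made by catalyst-controlled cyclopropanation and the quaternary centre by enolate methylation. Wittig reaction of 15 with the ylide of (3-methoxycarbonylpropyl)triphenylphosphonium bromide gives methyl (Z)-5-(3,5-dimethoxy-1-methylcyclohexa-2,5-dien-1-yl)pent-4-enoate F1, and diimide reduction gives the saturated ester F2. Deacylative diazo transfer (LiHMDS and 2,2,2-trifluoroethyl trifluoroacetate to the α-trifluoroacetyl ester F3, then MsN3/Et3N) gives the α-diazo ester F4. A chiral dirhodium(II) carboxylate (Rh2(S-PTTL)4 or its enantiomer, whichever gives the required C10 series, −78 °C) should cyclopropanate one of the two enol ethers to the methoxycyclopropane ester F5. PPTS in MeOH opens this donor–acceptor cyclopropane to the C6 dimethyl ketal ester F6 (ring A closed, A/B cis). LDA/MeI should methylate C4 from the convex face to give the quaternary ester F7, LiAlH4 gives the C18 alcohol F8, and the conditions of step 18 convert F8 into 23.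

Step 19. The electrophile may approach the wrong face of the enolate, or alkylation at oxygen or a second alkylation may compete, giving a mixture at C9. Fallback, from 23 back to 24: LiHMDS and allyl chloroformate give the allyl enol carbonate F9, and Pd-catalysed decarboxylative allylation (Pd2(dba)3, a t-BuPHOX ligand of the handedness that reinforces the convex-face preference, toluene) should deliver 24. The C–C bond is then formed inside a chiral Pd–enolate ion pair instead of by an external alkyl halide.

Step 21. Hydroperoxide addition to the hindered β,β-disubstituted enone may be slow, so that base-mediated epimerisation at C5 or C9 or poor facial selectivity intervenes. Fallback, from 26 back to 28 (skipping 27): copper-catalysed conjugate borylation (B2pin2, CuCl, NaOt-Bu, a bisphosphine, MeOH, THF) should give the tertiary β-boryl ketone F10 with boron on the α face, anti to the 10-methyl, and stereoretentive oxidation with NaBO3·4H2O should give 28 directly.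

Further compounds

F1 | step 17 | methyl (Z)-5-(3,5-dimethoxy-1-methylcyclohexa-2,5-dien-1-yl)pent-4-enoate | COC1=CC(C)(/C=C\CCC(=O)OC)C=C(OC)C1
F2 | step 17 | methyl 5-(3,5-dimethoxy-1-methylcyclohexa-2,5-dien-1-yl)pentanoate | COC1=CC(C)(CCCCC(=O)OC)C=C(OC)C1
F3 | step 17 | methyl 5-(3,5-dimethoxy-1-methylcyclohexa-2,5-dien-1-yl)-2-(trifluoroacetyl)pentanoate | COC1=CC(C)(CCCC(C(=O)OC)C(=O)C(F)(F)F)C=C(OC)C1
F4 | step 17 | methyl 2-diazo-5-(3,5-dimethoxy-1-methylcyclohexa-2,5-dien-1-yl)pentanoate | COC1=CC(C)(CCCC(=[N+]=[N-])C(=O)OC)C=C(OC)C1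
F5 | step 17 | methoxycyclopropane ester (C4 bridging C5 and C6 on the α face; A/B cis) | COC1=C[C@@]2(C)CCC[C@]3(C(=O)OC)[C@H]2[C@]3(OC)C1
F6 | step 17 | methyl 6,6,8-trimethoxy-10β-methyl-5β-H-decal-8(9)-ene-4-carboxylate (C4 configuration not defined) | COC1=C[C@@]2(C)CCCC(C(=O)OC)[C@H]2C(OC)(OC)C1
F7 | step 17 | methyl 6,6,8-trimethoxy-4β,10β-dimethyl-5β-H-decal-8(9)-ene-4α-carboxylate | COC1=C[C@@]2(C)CCC[C@@](C)(C(=O)OC)[C@H]2C(OC)(OC)C1
F8 | step 17 | 6,6,8-trimethoxy-4β,10β-dimethyl-5β-H-decal-8(9)-en-18-ol | COC1=C[C@@]2(C)CCC[C@@](C)(CO)[C@H]2C(OC)(OC)C1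
F9 | step 19 | allyl enol carbonate of 23 (8-allyloxycarbonyloxy-6,18-epoxy-4β,10β-dimethyl-5β-H-decala-6,8-diene) | C=CCOC(=O)OC1=C[C@@]2(C)CCC[C@@]3(C)COC(=C1)[C@@H]23
F10 | step 21 | 9β-allyl-18-hydroxy-4β,8β,10β-trimethyl-8α-(4,4,5,5-tetramethyl-1,3,2-dioxaborolan-2-yl)-5α-H-decalin-6-one | C=CC[C@@H]1[C@@]2(C)CCC[C@@](C)(CO)[C@@H]2C(=O)C[C@@]1(C)B3OC(C)(C)C(C)(C)O3
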